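The tetrahydrofuran (O1, C2, C3 bearing the benzyl group, C4 bearing the carbinol arm, C5) is re-drawn as a γ-lactone in which the carbinol oxygen acylates C2 and C5 is a carboxyl group. In that form the carbinol carbon and C4 are the β- and α-carbons of an aryl β-keto ester. A racemic, enolisable 2-aroylsuccinate (allyl ester at future C5, methyl ester at future C2) is therefore the key precursor: one ruthenium-catalysed transfer hydrogenation with dynamic kinetic resolution sets both centres, and the syn alcohol lactonises onto the methyl ester. C3 is then benzylated trans to the carboxyl, and the lactone is relayed into the ether ring through reduction and mesylate displacement at C5.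

Key step: step 4

Remark: the ring numbering O1, C2, C3 (benzyl), C4 (carbinol arm), C5 is used throughout; the target's two ring substituents are cis (3S,4R, with an (S)-carbinol), which corresponds to the all-trans lactone of the relay, and both phenols are carried as triisopropylsilyl ethers because these resist the amide bases, alkoxides and hydrides of the route.

**Step 1**
Reactants: 1 methyl vanillate
Product: 2 methyl 3-methoxy-4-(triisopropylsilyloxy)benzoate
Conditions: TIPSCl, imidazole, DMF, rt
Reagents that add atoms: triisopropylsilyl chloride, CC(C)[Si](Cl)(C(C)C)C(C)C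
Why: Imidazole-promoted O-silylation of the phenol (silyl ether formation) should be clean because the phenol is the only nucleophilic site.

**Step 2**
Reactants: 2 methyl 3-methoxy-4-(triisopropylsilyloxy)benzoate; 3 allyl acetate
Product: 4 allyl 3-[3-methoxy-4-(triisopropylsilyloxy)phenyl]-3-oxopropanoate
Conditions: LiN(SiMe3)2 (3 equiv), 3 (1.5 equiv), THF, −78 °C; then 2, −78 → 0 °C; 1 M HCl
Reagents that add atoms: none
Why: In this crossed Claisen condensation the aryl ester cannot enolise, the lithium enolate of 3 is preformed cold and used in excess, and deprotonation of the β-keto ester by the spare base should pull the equilibrium to 4.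

**Step 3**
Reactants: 4 allyl 3-[3-methoxy-4-(triisopropylsilyloxy)phenyl]-3-oxopropanoate; 5 methyl bromoacetate
Product: 6 1-allyl 4-methyl 2-[3-methoxy-4-(triisopropylsilyloxy)benzoyl]succinate (racemic)
Conditions: NaH (1.05 equiv), THF, 0 °C; then 5, 0 °C → rt
Reagents that add atoms: none
Why: C-Alkylation (SN2) of the stabilised sodium enolate of the β-keto ester with the reactive α-bromo ester should stop at monoalkylation with one equivalent of base, and the new centre is deliberately left racemic because the next step epimerises it.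

**Step 4**
Reactants: 6 1-allyl 4-methyl 2-[3-methoxy-4-(triisopropylsilyloxy)benzoyl]succinate (racemic)
Product: 8 allyl (2S,3S)-2-[3-methoxy-4-(triisopropylsilyloxy)phenyl]-5-oxotetrahydrofuran-3-carboxylate, via syn hydroxy diester 7 (not isolated)
Conditions: RuCl(p-cymene)[(S,S)-TsDPEN] (2 mol %), HCO2H–Et3N (5:2), DMF, 40 °C
Reagents that add atoms: none
Why: This is a Noyori–Ikariya asymmetric transfer hydrogenation run as a dynamic kinetic resolution, in which the ruthenium amide takes hydride and proton from formic acid (releasing CO2) and the Ru–H/N–H pair passes them to the aryl ketone through an outer-sphere six-membered transition state. The closest known reaction type is the dynamic kinetic transfer hydrogenation of α-substituted aryl β-keto esters with RuCl(arene)(TsDPEN) catalysts. The carbinol centre is set by the catalyst, since with the (S,S)-ligand the aryl ring lies under the p-cymene ligand (CH/π contact) and hydride should add to the face that gives the (S)-alcohol, as with simple aryl ketones. The α-centre (future ring C4) is set by the resolution, since the enantiomers of 6 interconvert through the enol in the triethylammonium formate medium faster than either is reduced and the catalyst should take the one that leads to the syn (S,S) hydroxy diester 7. The hydroxyl of 7 then attacks the methyl ester in a 5-exo-trig acyl substitution that closes the γ-lactone with loss of methanol, syn 7 giving the trans 2,3-disubstituted ring, whereas the allyl ester could only close a four-membered ring and stays intact. The step needs syn selectivity together with fast racemisation, which the acidic C–H between the two carbonyl groups and the catalyst's preference for the aryl ketone as the only reducible group should secure.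

**Step 5**
Reactants: 8 allyl (2S,3S)-2-[3-methoxy-4-(triisopropylsilyloxy)phenyl]-5-oxotetrahydrofuran-3-carboxylate
Product: 9 (2S,3S)-2-[3-methoxy-4-(triisopropylsilyloxy)phenyl]-5-oxotetrahydrofuran-3-carboxylic acid
Conditions: Pd(PPh3)4 (5 mol %), morpholine, THF, rt; then aq. KHSO4
Reagents that add atoms: none
Why: In this Tsuji–Trost deallylation zerovalent palladium ionises only the allyl ester to a π-allyl complex that morpholine traps, so the lactone, the silyl ether and both stereocentres should be untouched.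

**Step 6**
Reactants: 10 vanillin
Product: 11 3-methoxy-4-(triisopropylsilyloxy)benzaldehyde
Conditions: TIPSCl, imidazole, DMF, rt
Reagents that add atoms: triisopropylsilyl chloride, CC(C)[Si](Cl)(C(C)C)C(C)C
Why: Imidazole-promoted O-silylation of the phenol (silyl ether formation) leaves the aldehyde unchanged.

**Step 7**
Reactants: 11 3-methoxy-4-(triisopropylsilyloxy)benzaldehyde
Product: 12 [3-methoxy-4-(triisopropylsilyloxy)phenyl]methanol
Conditions: NaBH4, MeOH, 0 °C
Reagents that add atoms: none
Why: Borohydride reduction of the aryl aldehyde to the benzylic alcohol is fast at 0 °C, and the hindered aryl silyl ether should survive cold methanolic borohydride.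

**Step 8**
Reactants: 12 [3-methoxy-4-(triisopropylsilyloxy)phenyl]methanol
Product: 13 4-(bromomethyl)-2-methoxy-1-(triisopropylsilyloxy)benzene
Conditions: PBr3, Et2O, 0 °C
Reagents that add atoms: phosphorus tribromide, BrP(Br)Br
Why: Bromination of the benzylic alcohol through its phosphite ester (nucleophilic substitution by bromide) is rapid for this electron-rich benzylic position, and the bromide should be used at once because it is reactive.

**Step 9**
Reactants: 9 (2S,3S)-2-[3-methoxy-4-(triisopropylsilyloxy)phenyl]-5-oxotetrahydrofuran-3-carboxylic acid; 13 4-(bromomethyl)-2-methoxy-1-(triisopropylsilyloxy)benzene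
Product: 14 (2S,3S,4S)-4-[3-methoxy-4-(triisopropylsilyloxy)benzyl]-2-[3-methoxy-4-(triisopropylsilyloxy)phenyl]-5-oxotetrahydrofuran-3-carboxylic acid
Conditions: NaN(SiMe3)2 (2.2 equiv), THF, −78 °C; then 13, −78 → −40 °C; 1 M HCl
Reagents that add atoms: none
Why: In this α-alkylation of a paraconic acid dianion the carboxylate formed first blocks deprotonation at its own α-carbon (and thus ring opening), the second equivalent forms the lactone enolate, and the bromide should add to the face opposite the adjacent carboxylate, which sets the new centre (future ring C3) trans to it.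

**Step 10**
Reactants: 14 (2S,3S,4S)-4-[3-methoxy-4-(triisopropylsilyloxy)benzyl]-2-[3-methoxy-4-(triisopropylsilyloxy)phenyl]-5-oxotetrahydrofuran-3-carboxylic acid
Product: 15 (3S,4R,5S)-4-(hydroxymethyl)-3-[3-methoxy-4-(triisopropylsilyloxy)benzyl]-5-[3-methoxy-4-(triisopropylsilyloxy)phenyl]dihydrofuran-2(3H)-one
Conditions: BH3·SMe2, THF, 0 °C → rt; then H2O
Reagents that add atoms: none
Why: Chemoselective borane reduction of the carboxylic acid through its acyloxyborane should leave the much less reactive lactone and the silyl ethers alone, and no stereocentre is touched.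

**Step 11**
Reactants: 15 (3S,4R,5S)-4-(hydroxymethyl)-3-[3-methoxy-4-(triisopropylsilyloxy)benzyl]-5-[3-methoxy-4-(triisopropylsilyloxy)phenyl]dihydrofuran-2(3H)-one
Product: 16 {(2S,3R,4S)-4-[3-methoxy-4-(triisopropylsilyloxy)benzyl]-2-[3-methoxy-4-(triisopropylsilyloxy)phenyl]-5-oxotetrahydrofuran-3-yl}methyl methanesulfonate
Conditions: MsCl, Et3N, CH2Cl2, 0 °C
Reagents that add atoms: methanesulfonyl chloride, CS(=O)(=O)Cl
Why: Sulfonylation of the only free hydroxyl gives the leaving group at future C5 while the lactone keeps the other two oxygens masked, so only this carbon is activated.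

**Step 12**
Reactants: 16 {(2S,3R,4S)-4-[3-methoxy-4-(triisopropylsilyloxy)benzyl]-2-[3-methoxy-4-(triisopropylsilyloxy)phenyl]-5-oxotetrahydrofuran-3-yl}methyl methanesulfonate
Product: 18 (3S,4R)-3-[3-methoxy-4-(triisopropylsilyloxy)benzyl]-4-{(S)-hydroxy[3-methoxy-4-(triisopropylsilyloxy)phenyl]methyl}tetrahydrofuran, via diol mesylate 17 (not isolated)
Conditions: LiBH4, THF, 0 °C → rt; then KOt-Bu, 0 °C
Reagents that add atoms: none
Why: Reductive lactone opening followed by intramolecular Williamson etherification should work because LiBH4 reduces lactones far faster than it displaces primary mesylates, and the new primary alkoxide at future C2 then closes the ring on C5 in a 5-exo-tet displacement, whereas the benzylic oxygen could only form a four-membered ring.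

**Step 13**
Reactants: 18 (3S,4R)-3-[3-methoxy-4-(triisopropylsilyloxy)benzyl]-4-{(S)-hydroxy[3-methoxy-4-(triisopropylsilyloxy)phenyl]methyl}tetrahydrofuran
Product: 19 (3S,4R)-3-(4-hydroxy-3-methoxybenzyl)-4-[(S)-hydroxy(4-hydroxy-3-methoxyphenyl)methyl]tetrahydrofuran (CNP0234428.2)
Conditions: Bu4NF, AcOH, THF, 0 °C
Reagents that add atoms: none
Why: Fluoride-induced cleavage of both aryl silyl ethers is fast at 0 °C, and the acetic acid buffer keeps the phenols protonated so that the p-hydroxybenzylic alcohol should not eliminate to a quinone methide.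

**Compound list**

1 | methyl vanillate | COC(=O)c1ccc(O)c(OC)c1 | starting material
2 | methyl 3-methoxy-4-(triisopropylsilyloxy)benzoate | COC(=O)c1ccc(O[Si](C(C)C)(C(C)C)C(C)C)c(OC)c1 | intermediate
3 | allyl acetate | CC(=O)OCC=C | starting material
4 | allyl 3-[3-methoxy-4-(triisopropylsilyloxy)phenyl]-3-oxopropanoate | C=CCOC(=O)CC(=O)c1ccc(O[Si](C(C)C)(C(C)C)C(C)C)c(OC)c1 | intermediate
5 | methyl bromoacetate | COC(=O)CBr | starting material
6 | 1-allyl 4-methyl 2-[3-methoxy-4-(triisopropylsilyloxy)benzoyl]succinate (racemic) | COC(=O)CC(C(=O)OCC=C)C(=O)c1ccc(O[Si](C(C)C)(C(C)C)C(C)C)c(OC)c1 | intermediate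
7 | 1-allyl 4-methyl (S)-2-{(S)-hydroxy[3-methoxy-4-(triisopropylsilyloxy)phenyl]methyl}succinate (syn) | O[C@H](c1ccc(O[Si](C(C)C)(C(C)C)C(C)C)c(OC)c1)[C@@H](C(=O)OCC=C)CC(=O)OC | intermediate
8 | allyl (2S,3S)-2-[3-methoxy-4-(triisopropylsilyloxy)phenyl]-5-oxotetrahydrofuran-3-carboxylate (trans) | O=C1O[C@H](c2ccc(O[Si](C(C)C)(C(C)C)C(C)C)c(OC)c2)[C@@H](C(=O)OCC=C)C1 | intermediate
9 | (2S,3S)-2-[3-methoxy-4-(triisopropylsilyloxy)phenyl]-5-oxotetrahydrofuran-3-carboxylic acid | O=C1O[C@H](c2ccc(O[Si](C(C)C)(C(C)C)C(C)C)c(OC)c2)[C@@H](C(=O)O)C1 | intermediate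
10 | vanillin | COc1cc(C=O)ccc1O | starting material
11 | 3-methoxy-4-(triisopropylsilyloxy)benzaldehyde | COc1cc(C=O)ccc1O[Si](C(C)C)(C(C)C)C(C)C | intermediate
12 | [3-methoxy-4-(triisopropylsilyloxy)phenyl]methanol | COc1cc(CO)ccc1O[Si](C(C)C)(C(C)C)C(C)C | intermediate
13 | 4-(bromomethyl)-2-methoxy-1-(triisopropylsilyloxy)benzene | COc1cc(CBr)ccc1O[Si](C(C)C)(C(C)C)C(C)C | intermediate
14 | (2S,3S,4S)-4-[3-methoxy-4-(triisopropylsilyloxy)benzyl]-2-[3-methoxy-4-(triisopropylsilyloxy)phenyl]-5-oxotetrahydrofuran-3-carboxylic acid (all-trans) | O=C1O[C@H](c2ccc(O[Si](C(C)C)(C(C)C)C(C)C)c(OC)c2)[C@@H](C(=O)O)[C@@H]1Cc3ccc(O[Si](C(C)C)(C(C)C)C(C)C)c(OC)c3 | intermediate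
15 | (3S,4R,5S)-4-(hydroxymethyl)-3-[3-methoxy-4-(triisopropylsilyloxy)benzyl]-5-[3-methoxy-4-(triisopropylsilyloxy)phenyl]dihydrofuran-2(3H)-one | O=C1O[C@H](c2ccc(O[Si](C(C)C)(C(C)C)C(C)C)c(OC)c2)[C@@H](CO)[C@@H]1Cc3ccc(O[Si](C(C)C)(C(C)C)C(C)C)c(OC)c3 | intermediate
16 | {(2S,3R,4S)-4-[3-methoxy-4-(triisopropylsilyloxy)benzyl]-2-[3-methoxy-4-(triisopropylsilyloxy)phenyl]-5-oxotetrahydrofuran-3-yl}methyl methanesulfonate | O=C1O[C@H](c2ccc(O[Si](C(C)C)(C(C)C)C(C)C)c(OC)c2)[C@@H](COS(C)(=O)=O)[C@@H]1Cc3ccc(O[Si](C(C)C)(C(C)C)C(C)C)c(OC)c3 | intermediate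
17 | (2R,3S)-4-hydroxy-2-{(S)-hydroxy[3-methoxy-4-(triisopropylsilyloxy)phenyl]methyl}-3-[3-methoxy-4-(triisopropylsilyloxy)benzyl]butyl methanesulfonate | O[C@H](c1ccc(O[Si](C(C)C)(C(C)C)C(C)C)c(OC)c1)[C@@H](COS(C)(=O)=O)[C@@H](CO)Cc2ccc(O[Si](C(C)C)(C(C)C)C(C)C)c(OC)c2 | intermediate
18 | (3S,4R)-3-[3-methoxy-4-(triisopropylsilyloxy)benzyl]-4-{(S)-hydroxy[3-methoxy-4-(triisopropylsilyloxy)phenyl]methyl}tetrahydrofuran (cis) | O[C@H](c1ccc(O[Si](C(C)C)(C(C)C)C(C)C)c(OC)c1)[C@H]2COC[C@H]2Cc3ccc(O[Si](C(C)C)(C(C)C)C(C)C)c(OC)c3 | intermediate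
19 | (3S,4R)-3-(4-hydroxy-3-methoxybenzyl)-4-[(S)-hydroxy(4-hydroxy-3-methoxyphenyl)methyl]tetrahydrofuran | COc1cc(C[C@@H]2COC[C@@H]2[C@H](O)c2ccc(O)c(OC)c2)ccc1O | target

**Step count**

Total steps: 13.
Longest linear sequence: 10 steps (steps 1–5 and 9–13); the bromide 13 is made in a 3-step side branch (steps 6–8).

**Steps most likely to fail**

1. Step 4 (key step). The catalyst may discriminate poorly between the two interconverting enantiomers of 6 (low syn selectivity), hydride transfer to the electron-rich aryl ketone may be slow relative to racemisation, or lactonisation may stall. Fallback, an auxiliary-controlled aldol in place of the catalytic reduction, setting out from aldehyde 11 and coming back at acid 9: (S)-4-benzyl-3-(4-methoxy-4-oxobutanoyl)oxazolidin-2-one F1, made from (S)-4-benzyloxazolidin-2-one, n-BuLi and methyl 4-chloro-4-oxobutanoate, is converted into its Z boron enolate (Bu2BOTf, i-Pr2NEt, CH2Cl2, −78 °C) and added to 11 in an Evans syn aldol reaction. The syn aldol adduct F2 should lactonise onto its methyl ester, on standing or with a trace of acid, to the trans lactone imide F3. LiOH–H2O2 (THF–H2O, 0 °C) should then remove the auxiliary and deliver 9.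

2. Step 12. Hydride may displace the mesylate before the lactone is fully reduced, or the lactol-stage alkoxide may close onto C5 to give a bicyclic acetal, so that the ether ring is not formed cleanly. Fallback, in which no hydride meets a leaving group, setting out from acid 14 and coming back at target 19: LiBH4 in THF should reduce only the lactone of the lithium carboxylate of 14 to the dihydroxy acid F4. On mild acidification F4 can close only a γ-lactone, through the new primary hydroxyl, giving the isomeric lactone F5 with the benzylic hydroxyl free. Silylation (TIPSOTf, 2,6-lutidine) gives the silyl ether F6, LiAlH4 reduction gives the 1,4-diol F7, and monotosylation with spontaneous cyclisation (TsCl, pyridine) gives the tris-silyl tetrahydrofuran F8, from which Bu4NF–AcOH removes all three silyl groups to give 19.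

3. Step 9. The dianion may react sluggishly, the carboxylate may be O-benzylated, or the facial selectivity of C-alkylation may be poor. Fallback, a mono-enolate of the ester with the deprotection moved behind the alkylation, setting out from allyl ester 8 and coming back at acid 14: kinetic deprotonation of 8 at the lactone CH2 with LiN(SiMe3)2 (1.05 equiv, THF, −78 °C) and addition of 13 should give the benzylated allyl ester F9, again trans to the ester. Pd(PPh3)4 with morpholine then releases 14.

**Further compounds**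

F1 | step 4 | (S)-4-benzyl-3-(4-methoxy-4-oxobutanoyl)oxazolidin-2-one | COC(=O)CCC(=O)N1[C@@H](Cc2ccccc2)COC1=O
F2 | step 4 | methyl (3S,4S)-3-[(S)-4-benzyl-2-oxooxazolidine-3-carbonyl]-4-hydroxy-4-[3-methoxy-4-(triisopropylsilyloxy)phenyl]butanoate | O[C@H](c1ccc(O[Si](C(C)C)(C(C)C)C(C)C)c(OC)c1)[C@@H](C(=O)N2[C@@H](Cc3ccccc3)COC2=O)CC(=O)OC
F3 | step 4 | (S)-4-benzyl-3-{(2S,3S)-2-[3-methoxy-4-(triisopropylsilyloxy)phenyl]-5-oxotetrahydrofuran-3-carbonyl}oxazolidin-2-one | O=C1O[C@H](c2ccc(O[Si](C(C)C)(C(C)C)C(C)C)c(OC)c2)[C@@H](C(=O)N3[C@@H](Cc4ccccc4)COC3=O)C1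
F4 | step 12 | (2S,3S)-4-hydroxy-2-{(S)-hydroxy[3-methoxy-4-(triisopropylsilyloxy)phenyl]methyl}-3-[3-methoxy-4-(triisopropylsilyloxy)benzyl]butanoic acid | O[C@H](c1ccc(O[Si](C(C)C)(C(C)C)C(C)C)c(OC)c1)[C@@H](C(=O)O)[C@@H](CO)Cc2ccc(O[Si](C(C)C)(C(C)C)C(C)C)c(OC)c2
F5 | step 12 | (3S,4S)-3-{(S)-hydroxy[3-methoxy-4-(triisopropylsilyloxy)phenyl]methyl}-4-[3-methoxy-4-(triisopropylsilyloxy)benzyl]dihydrofuran-2(3H)-one | O[C@H](c1ccc(O[Si](C(C)C)(C(C)C)C(C)C)c(OC)c1)[C@H]2C(=O)OC[C@H]2Cc3ccc(O[Si](C(C)C)(C(C)C)C(C)C)c(OC)c3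
F6 | step 12 | (3S,4S)-4-[3-methoxy-4-(triisopropylsilyloxy)benzyl]-3-{(S)-[3-methoxy-4-(triisopropylsilyloxy)phenyl](triisopropylsilyloxy)methyl}dihydrofuran-2(3H)-one | CC(C)[Si](C(C)C)(C(C)C)O[C@H](c1ccc(O[Si](C(C)C)(C(C)C)C(C)C)c(OC)c1)[C@H]2C(=O)OC[C@H]2Cc3ccc(O[Si](C(C)C)(C(C)C)C(C)C)c(OC)c3
F7 | step 12 | (2R,3S)-2-{(S)-[3-methoxy-4-(triisopropylsilyloxy)phenyl](triisopropylsilyloxy)methyl}-3-[3-methoxy-4-(triisopropylsilyloxy)benzyl]butane-1,4-diol | CC(C)[Si](C(C)C)(C(C)C)O[C@H](c1ccc(O[Si](C(C)C)(C(C)C)C(C)C)c(OC)c1)[C@@H](CO)[C@@H](CO)Cc2ccc(O[Si](C(C)C)(C(C)C)C(C)C)c(OC)c2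
F8 | step 12 | (3S,4R)-3-[3-methoxy-4-(triisopropylsilyloxy)benzyl]-4-{(S)-[3-methoxy-4-(triisopropylsilyloxy)phenyl](triisopropylsilyloxy)methyl}tetrahydrofuran | CC(C)[Si](C(C)C)(C(C)C)O[C@H](c1ccc(O[Si](C(C)C)(C(C)C)C(C)C)c(OC)c1)[C@H]2COC[C@H]2Cc3ccc(O[Si](C(C)C)(C(C)C)C(C)C)c(OC)c3
F9 | step 9 | allyl (2S,3S,4S)-4-[3-methoxy-4-(triisopropylsilyloxy)benzyl]-2-[3-methoxy-4-(triisopropylsilyloxy)phenyl]-5-oxotetrahydrofuran-3-carboxylate | O=C1O[C@H](c2ccc(O[Si](C(C)C)(C(C)C)C(C)C)c(OC)c2)[C@@H](C(=O)OCC=C)[C@@H]1Cc3ccc(O[Si](C(C)C)(C(C)C)C(C)C)c(OC)c3
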